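Of the L charged to each flask, part goes into chains and part stays free, and the J charged counts the chains that share the bound part.

    D + X → L + X, rate k1*[X] as long as [D] is above zero (k1 = 0.25 min⁻¹)
    L + J → X + D (k2 = 0.68 M⁻¹ min⁻¹)
    L + X → D + X, rate k3*[X]*[L] (k3 = 1.2 M⁻¹ min⁻¹)
    D → Q (k4 = 2.1 × 10⁻⁵ min⁻¹)

- ash: L 0.50 M; J 2.5 mol%; time 12 h
- oak: L 0.25 M; J 2.5 mol%; time 12 h

- the average divides the monomer in chains by the number of chains begun, living and dead together
- run time (ash): 12 h

- which of the two ends with the longer chains by the average number of monomer units in a chain (chains begun, living or dead) ("neither" if they lie within 10%) (ash / oak / neither)
- average number of monomer units in a chain (chains begun, living or dead) at the end, ash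
- average number of monomer units in a chain (chains begun, living or dead) at the end, oak

I reckon with two amounts: the L charged and a level of free L. The propagation step takes L at a rate proportional to X and to L, and the unzipping step returns it, as long as D is above zero, at a rate proportional to X. X stands in both, so the two cancel at 0.208 M, the equilibrium monomer concentration. As a fraction of the charge this leaves 41.7% free in ash and 83.3% free in oak. I take the rest to lie in D, and dividing it by the loading of J gives the length.

Two conditions must hold, and a third process must be small. Even with L down at that level, J has a lifetime of 7.06 min, far shorter than the run, so I count the chains begun as the J charged. In oak, which has less X than ash once J is consumed, I reckon that free L closes on the level with a time constant of 2.22 h, shorter than the run. The half-life of D towards Q is 23 d, far longer than the run, so I drop that loss.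

I commit to 23.3 for ash and 6.67 for oak, so the longer chains are in ash.

The forecast names ash, with 23 for ash and 6.56 for oak, both figures a little below mine. Its grounds are that “both runs have time to relax to that ceiling within 12 h”.

The simulation gives ash the longer chains, 23.0 for ash against 6.60 for oak. A neighbouring flask has the recipe of ash with 0.30 M of L, the same loading and the same time. The same reckoning leaves 69.3% of its charge free and gives a length of 12.2. Simulated, that flask ends with 69.5% of its charge as L, 30.2% as D, and a length of 12.1.

The rate constants are invented; what happens was integrated by code.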